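**Plan**
1. Retrosynthesis: cut the C6 ester, the C8–C9 epoxide, the C6–H bond (back to a ketone) and the C8=C9 alkene (metathesis); then re-join the C1 methyl carbon C15 to C6 as a cyclobutanone; cut C4–C5 (aldol), the cyclobutanone (ketene [2+2]) and two C–C bonds of an acyclic diene ketone.
2. Enabling feature: the C4 carbinol is β to the C6 oxygen through C5 (an aldol retron), and C15 and C6 are cis on ring A. Tying C15 to C6 makes C1 the symmetric 3-position of an achiral cyclobutanone whose α-carbons C5 and C15 are enantiotopic.
3. Forward: chain (steps 1–2), cyclobutanone (3–4), ring A by a desymmetrising aldol that forms C4–C5 (5), C7 unit onto C6 (6), rhodium-catalysed C6–C15 cleavage that unveils the C1 methyl and the C6 ketone (7), ring B by metathesis (8), then carbinol, epoxide and ester (9–11).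
4. Stereochemistry: D-proline in step 5 sets C1, C4 and C5, and the obligatory cis fusion of the four- and five-membered rings later becomes the trans fusion of rings A and B. C6 comes from a thermodynamically controlled dissolving-metal reduction, C8 and C9 from a hydroxyl-directed epoxidation.

Key step: step 5

Remark: atoms are numbered as in the daucane skeleton and keep these numbers in all intermediates: C1 quaternary ring-fusion carbon (methyl C15), C2 and C3 ring-A methylenes, C4 isopropyl carbinol, C5 ring-fusion CH, C6 ester carbinol, C7, C8 (methyl, epoxide), C9 (epoxide), C10. Ring A is the cyclopentane, ring B the cycloheptane. Either C6 epimer of compound 12 serves, because that centre returns to the carbonyl level in step 7.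

**Step 1**
Reactants: 1 3-chloro-2-(chloromethyl)prop-1-ene; 2 vinylmagnesium bromide
Product: 3 2-(chloromethyl)penta-1,4-diene
Conditions: 2 (1 equiv) added to 1 (3 equiv), Li2CuCl4 (3 mol %), THF, −20 to 0 °C
Reagents that add atoms: none
Why: Copper-catalysed allylic substitution of a Grignard reagent on an allylic chloride, in which the direct and the allylically transposed pathway converge on the same 1,4-diene because 1 is symmetric, while the excess of 1 should hold back double substitution.

**Step 2**
Reactants: 4 3-methylbutan-2-one; 3 2-(chloromethyl)penta-1,4-diene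
Product: 6 2-methyl-6-methylidenenon-8-en-3-one, via lithium enolate 5 (not isolated)
Conditions: LiN(iPr)2, THF, −78 °C; then 3, NaI (10 mol %), DMPU, −78 to 0 °C
Reagents that add atoms: none
Why: Kinetic deprotonation at the methyl group gives the less substituted enolate, whose C-alkylation by the allylic chloride (ketone enolate alkylation) installs in one operation the C2–C3–C4(=O)–isopropyl arm and the 1,1-disubstituted alkene whose central carbon becomes C1.

**Step 3**
Reactants: 6 2-methyl-6-methylidenenon-8-en-3-one
Product: 7 rac-2,2-dichloro-3-(4-methyl-3-oxopentyl)-3-(prop-2-en-1-yl)cyclobutan-1-one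
Conditions: Cl3CCOCl (1.5 equiv), Zn(Cu) (2 equiv), POCl3, Et2O, 35 °C (dichloroketene made in the flask)
Reagents that add atoms: trichloroacetyl chloride, ClC(=O)C(Cl)(Cl)Cl
Why: Thermal ketene–alkene [2+2] cycloaddition, in which dichloroketene should prefer the more nucleophilic 1,1-disubstituted alkene (positive charge builds up on the tertiary carbon) over the monosubstituted allyl alkene and bonds its carbonyl carbon to the CH2 terminus, so that the future C1 becomes C3 of the cyclobutanone.

**Step 4**
Reactants: 7 rac-2,2-dichloro-3-(4-methyl-3-oxopentyl)-3-(prop-2-en-1-yl)cyclobutan-1-one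
Product: 8 3-(4-methyl-3-oxopentyl)-3-(prop-2-en-1-yl)cyclobutan-1-one
Conditions: Zn dust, AcOH, 25 to 50 °C
Reagents that add atoms: none
Why: Reductive dehalogenation of the α,α-dichloroketone through zinc enolates, which leaves the alkene and the side-chain ketone alone and delivers an achiral cyclobutanone whose two α-methylene groups are enantiotopic.

**Step 5**
Reactants: 8 3-(4-methyl-3-oxopentyl)-3-(prop-2-en-1-yl)cyclobutan-1-one
Product: 10 (1R,4R,5R)-4-hydroxy-4-(propan-2-yl)-1-(prop-2-en-1-yl)bicyclo[3.2.0]heptan-6-one, via proline enamine 9 (not isolated)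
Conditions: (R)-proline (30 mol %), DMSO (0.05 M), 25 to 40 °C
Reagents that add atoms: none
Why: Proposed new method: D-proline condenses with the strained, unhindered cyclobutanone carbonyl rather than with the hindered isopropyl ketone to give enamine 9 at one of the two enantiotopic α-methylenes, and the enamine carbon C5 adds to the acid-activated side-chain ketone C4 in a 5-(enolexo)-exo-trig aldol that closes ring A, after which hydrolysis returns the catalyst. The closest known reaction types are the proline-catalysed desymmetrising intramolecular aldol of prochiral cyclic diketones (Hajos–Parrish type) and the proline-type intermolecular aldol desymmetrisation of 3-substituted cyclobutanones, whereas a cyclobutanone donor with a tethered unactivated ketone acceptor has no direct precedent. Because the tether starts at C1 next to the attacked carbon of a four-membered ring, ring A can only form cis-fused to the cyclobutanone (bicyclo[3.2.0]), which places the cyclobutanone CH2 (the future C1 methyl) cis to C6 and the allyl group cis to H5, the relationship that later becomes the trans fusion of rings A and B. C5 and, through the choice between the two enantiotopic methylenes, the quaternary C1 are set by the catalyst, since attack on the enamine face that carries the carboxylic acid should give (R) at C5 of 10 with the D-catalyst by analogy with intermolecular proline aldols; C4 is set by the hydrogen bond from that acid to the ketone oxygen, which turns the oxygen toward C6 and leaves the isopropyl group on the convex face. The step needs chemoselective enamine formation, enantiotopic-group selection and a favourable aldol equilibrium, which are secured by the strain-activated cyclobutanone carbonyl, by the chain reaching only the α-carbon on its own face of the matched enamine, and by the fact that the aldol cannot dehydrate because the enone would be a ring-fusion cyclobutenone.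

**Step 6**
Reactants: 10 (1R,4R,5R)-4-hydroxy-4-(propan-2-yl)-1-(prop-2-en-1-yl)bicyclo[3.2.0]heptan-6-one; 11 (2-methylprop-2-en-1-yl)magnesium chloride
Product: 12 6-(2-methylprop-2-en-1-yl)-4-(propan-2-yl)-1-(prop-2-en-1-yl)bicyclo[3.2.0]heptane-4,6-diol (C1, C4, C5 as in 10; 6-hydroxyl drawn on the ring-A face)
Conditions: 11 (3 equiv), THF, −78 to 0 °C; aqueous NH4Cl
Reagents that add atoms: none
Why: Grignard 1,2-addition to the strained and therefore very electrophilic cyclobutanone carbonyl after the first equivalent has deprotonated the tertiary hydroxyl, attack being expected from the convex face, although the configuration of this carbinol is of no consequence because the carbon returns to the carbonyl level in step 7.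

**Step 7**
Reactants: 12 6-(2-methylprop-2-en-1-yl)-4-(propan-2-yl)-1-(prop-2-en-1-yl)bicyclo[3.2.0]heptane-4,6-diol
Product: 13 1-[2-hydroxy-5-methyl-2-(propan-2-yl)-5-(prop-2-en-1-yl)cyclopentyl]-3-methylbut-3-en-1-one (acyl group, 2-hydroxyl and 5-methyl mutually cis)
Conditions: [Rh(OH)(cod)]2 (2.5 mol %), rac-BINAP (6 mol %), toluene, 80 °C
Reagents that add atoms: none
Why: Rhodium-catalysed ring opening of a tertiary cyclobutanol by β-carbon elimination from the rhodium alkoxide, driven by release of ring strain and expected to cleave the bond to the unsubstituted ring CH2 because that gives a primary alkyl–rhodium without β-hydrogens (the alternative is a secondary alkyl–rhodium between two quaternary carbons), whose protonation by a hydroxyl group turns this CH2 into the C1 methyl while C6 emerges as the ketone and the stereocentres at C1, C4 and C5 stay untouched.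

**Step 8**
Reactants: 13 1-[2-hydroxy-5-methyl-2-(propan-2-yl)-5-(prop-2-en-1-yl)cyclopentyl]-3-methylbut-3-en-1-one
Product: 14 (1R,4R,5R)-4-hydroxydauc-8-en-6-one (trans-fused; 4-hydroxyl cis to the C1 methyl)
Conditions: second-generation Hoveyda–Grubbs catalyst (5 mol %), 1,4-benzoquinone (10 mol %), toluene (0.005 M), 60 °C
Reagents that add atoms: none
Why: Ring-closing olefin metathesis between the allyl group on C1 and the 2-methylallyl ketone side chain on C5, which are trans on ring A, closes the seven-membered ring B as the trans-fused system with the trisubstituted C8=C9 alkene and loss of ethene, benzoquinone being added to suppress hydride-induced migration of the β,γ-double bond.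

**Step 9**
Reactants: 14 (1R,4R,5R)-4-hydroxydauc-8-en-6-one
Product: 15 (1R,4R,5S,6S)-dauc-8-ene-4,6-diol
Conditions: Li, NH3(l), THF, EtOH, −78 °C; then NH4Cl
Reagents that add atoms: none
Why: Dissolving-metal reduction of the ketone, which proceeds through a configurationally mobile ketyl and carbanion and therefore should give the thermodynamically preferred equatorial alcohol, namely the 6-hydroxyl on the face opposite to the pseudo-axial C1 methyl (cis to H5), whereas hydride reagents would be expected to attack from that open face and give the axial epimer; the isolated trisubstituted alkene is inert to these conditions.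

**Step 10**
Reactants: 15 (1R,4R,5S,6S)-dauc-8-ene-4,6-diol
Product: 16 (1R,4R,5S,6S,8R,9S)-8,9-epoxydaucane-4,6-diol
Conditions: VO(acac)2 (5 mol %), t-BuOOH (1.5 equiv), CH2Cl2, 0 to 25 °C
Reagents that add atoms: tert-butyl hydroperoxide, CC(C)(C)OO
Why: Vanadium-catalysed hydroxyl-directed epoxidation, in which the homoallylic C6 hydroxyl binds the metal peroxide and delivers oxygen to its own face of the C8=C9 alkene, a face that is also the one away from the pseudo-axial C1 methyl, so that the epoxide oxygen ends cis to the C6 oxygen as in the target.

**Step 11**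
Reactants: 16 (1R,4R,5S,6S,8R,9S)-8,9-epoxydaucane-4,6-diol; 17 3,4-dimethoxybenzoyl chloride
Product: 18 (1R,4R,5S,6S,8R,9S)-8,9-epoxy-4-hydroxydaucan-6-yl 3,4-dimethoxybenzoate (CNP0251065.1)
Conditions: 17 (1.5 equiv), Et3N, DMAP (20 mol %), CH2Cl2, 0 to 25 °C
Reagents that add atoms: none
Why: DMAP-catalysed acylation (nucleophilic catalysis through the acylpyridinium ion) of the secondary C6 hydroxyl, which is the only acylable alcohol because the tertiary C4 hydroxyl is too hindered, under basic conditions that leave the epoxide closed.

**Compound list**
1 | 3-chloro-2-(chloromethyl)prop-1-ene | ClCC(=C)CCl | starting material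
2 | vinylmagnesium bromide | C=C[Mg]Br | starting material
3 | 2-(chloromethyl)penta-1,4-diene | ClCC(=C)CC=C | intermediate
4 | 3-methylbutan-2-one | CC(C)C(C)=O | starting material
5 | lithium 3-methylbut-1-en-2-olate (kinetic enolate) | [Li]OC(=C)C(C)C | intermediate
6 | 2-methyl-6-methylidenenon-8-en-3-one | CC(C)C(=O)CCC(=C)CC=C | intermediate
7 | rac-2,2-dichloro-3-(4-methyl-3-oxopentyl)-3-(prop-2-en-1-yl)cyclobutan-1-one | O=C1CC(CC=C)(CCC(=O)C(C)C)C1(Cl)Cl | intermediate
8 | 3-(4-methyl-3-oxopentyl)-3-(prop-2-en-1-yl)cyclobutan-1-one (achiral) | O=C1CC(CC=C)(CCC(=O)C(C)C)C1 | intermediate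
9 | (2R)-1-[3-(4-methyl-3-oxopentyl)-3-(prop-2-en-1-yl)cyclobut-1-en-1-yl]pyrrolidine-2-carboxylic acid (enamine toward the methylene that becomes C5) | OC(=O)[C@H]1CCCN1C1=C[C@@](CC=C)(CCC(=O)C(C)C)C1 | intermediate
10 | (1R,4R,5R)-4-hydroxy-4-(propan-2-yl)-1-(prop-2-en-1-yl)bicyclo[3.2.0]heptan-6-one (cis-fused; hydroxyl cis to the cyclobutanone) | O=C1C[C@]2(CC=C)CC[C@@](O)(C(C)C)[C@H]12 | intermediate
11 | (2-methylprop-2-en-1-yl)magnesium chloride | C=C(C)C[Mg]Cl | starting material
12 | 6-(2-methylprop-2-en-1-yl)-4-(propan-2-yl)-1-(prop-2-en-1-yl)bicyclo[3.2.0]heptane-4,6-diol (C1, C4, C5 as in 10; 6-hydroxyl on the ring-A face) | C=C(C)C[C@@]1(O)C[C@]2(CC=C)CC[C@@](O)(C(C)C)[C@H]12 | intermediate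
13 | 1-[2-hydroxy-5-methyl-2-(propan-2-yl)-5-(prop-2-en-1-yl)cyclopentyl]-3-methylbut-3-en-1-one (acyl, 2-hydroxyl and 5-methyl mutually cis) | C=C(C)CC(=O)[C@@H]1[C@@](C)(CC=C)CC[C@@]1(O)C(C)C | intermediate
14 | (1R,4R,5R)-4-hydroxydauc-8-en-6-one (trans-fused) | O=C1CC(C)=CC[C@@]2(C)CC[C@@](O)(C(C)C)[C@H]12 | intermediate
15 | (1R,4R,5S,6S)-dauc-8-ene-4,6-diol (6-hydroxyl cis to H5) | O[C@H]1CC(C)=CC[C@@]2(C)CC[C@@](O)(C(C)C)[C@H]12 | intermediate
16 | (1R,4R,5S,6S,8R,9S)-8,9-epoxydaucane-4,6-diol (epoxide oxygen cis to the 6-hydroxyl) | O[C@H]1C[C@@]2(C)O[C@H]2C[C@@]2(C)CC[C@@](O)(C(C)C)[C@H]12 | intermediate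
17 | 3,4-dimethoxybenzoyl chloride | COc1ccc(C(Cl)=O)cc1OC | starting material
18 | (1R,4R,5S,6S,8R,9S)-8,9-epoxy-4-hydroxydaucan-6-yl 3,4-dimethoxybenzoate (CNP0251065.1) | COc1ccc(C(=O)O[C@H]2C[C@@]3(C)O[C@H]3C[C@@]3(C)CC[C@@](O)(C(C)C)[C@H]23)cc1OC | target

**Total step count:** 11 steps.
**Longest linear sequence:** 11 steps (the route is fully linear from 1).

**Steps most likely to fail**

First, step 5. The enamine aldol may stall because the equilibrium with the hindered ketone acceptor is unfavourable, the cyclobutanone may self-condense intermolecularly, or the selection between the two enantiotopic methylenes may be poor. The fallback sets out from 8 and closes the ring without a chiral catalyst by a base-mediated intramolecular aldol (KOt-Bu, t-BuOH/THF, 0 °C, high dilution). The cis fusion and the inward-pointing hydroxyl are still dictated by the bicycle, so this gives racemic 10 F1. Its enantiomers are separated by preparative chromatography on a chiral stationary phase, and the (1R,4R,5R) enantiomer re-enters the route as 10.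

Second, step 7. The C–C cleavage may go astray by retro-aldol opening of ring A through a rhodium alkoxide of the free tertiary C4 hydroxyl, by insertion of the alkyl–rhodium into a pendant alkene before it is protonated, or by migration of the β,γ-double bond into conjugation. The fallback sets out from 10 and masks the tertiary hydroxyl with N-(trimethylsilyl)imidazole in CH2Cl2 to give the trimethylsilyl ether of 10 F2. Reagent 11 is added as in step 6 to give the monoprotected cyclobutanol F3. The same rhodium-catalysed ring opening is then run on this substrate, which carries only the cyclobutanol hydroxyl, to give the trimethylsilyl ether of 13 F4. Mild methanolysis (PPTS, MeOH) returns 13.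

Third, step 9. Facial selectivity at C6 may be poor if the intermediate carbanion is protonated kinetically before it settles into the equatorial arrangement. The fallback sets out from 14 and reduces with LiBH(s-Bu)3 in THF at −78 °C. Hydride should come from the open face of H5, away from the C1 methyl, and give the 6-epimer of 15 F5. Mitsunobu esterification with 3,4-dimethoxybenzoic acid (PPh3, DIAD, toluene) inverts C6 and gives the 6-O-(3,4-dimethoxybenzoyl) derivative of 15 F6. Epoxidation with mCPBA (NaHCO3, CH2Cl2) on the face away from the C1 methyl then arrives at 18.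

**Further compounds**
F1 | step 5 | racemic 10 (both enantiomers) | O=C1C[C@]2(CC=C)CC[C@@](O)(C(C)C)[C@H]12.O=C1C[C@@]2(CC=C)CC[C@](O)(C(C)C)[C@@H]12
F2 | step 7 | trimethylsilyl ether of 10 | O=C1C[C@]2(CC=C)CC[C@@](O[Si](C)(C)C)(C(C)C)[C@H]12
F3 | step 7 | 4-O-trimethylsilyl ether of 12 | C=C(C)C[C@@]1(O)C[C@]2(CC=C)CC[C@@](O[Si](C)(C)C)(C(C)C)[C@H]12
F4 | step 7 | trimethylsilyl ether of 13 | C=C(C)CC(=O)[C@@H]1[C@@](C)(CC=C)CC[C@@]1(O[Si](C)(C)C)C(C)C
F5 | step 9 | 6-epimer of 15 | O[C@@H]1CC(C)=CC[C@@]2(C)CC[C@@](O)(C(C)C)[C@H]12
F6 | step 9 | 6-O-(3,4-dimethoxybenzoyl) derivative of 15 | COc1ccc(C(=O)O[C@H]2CC(C)=CC[C@@]3(C)CC[C@@](O)(C(C)C)[C@H]23)cc1OC
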